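**Retrosynthetic overview**
- Target 34 comes from macrocyclic enone 32 by reagent-controlled reduction at C3 and desilylation; 32 comes from oxidation of 31, whose 14-membered ring is closed last at C3–C4 by an intramolecular Nozaki–Hiyama–Kishi reaction of iodo-aldehyde 29.
- 29 comes from a C10–C11 boron aldol union of ε-lactone aldehyde 14 with (Z)-enone 25, followed by an Evans–Tishchenko reduction that sets C9 and places the acetate on O11.
- 14 comes from (S)-limonene: C10 hydroxylation, ring ozonolysis, asymmetric Corey–Chaykovsky epoxidation, then opening of the epoxide at its tertiary carbon by the acrylic acid (inversion at C12).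
- 25 comes from pent-3-yn-1-ol (hydrozirconation–iodination) and acetoin through a (Z)-selective Wittig olefination of an α-silyloxy ketone.
- Ring order: seven-membered lactone first (step 7), 14-membered carbocycle last (step 19).

Assumption 1: positions are named with cembrane locants: C1 = ring CH bearing C15; C2–C14 run round the carbocycle through C3(OH), C4(Me)=C5, C7=C8(Me), C9(OH), C11(OAc), C12(Me, O); C16 = lactone C=O; C17 = exocyclic CH2.
Assumption 2: in step 4 the enantiomer of the binaphtholate complex is chosen to deliver the (R)-epoxide 9.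

**Fragment A (steps 1–8)**

Step 1
Reactants: 1 (S)-(−)-limonene
Product: 4 2-[(1S)-4-methylcyclohex-3-en-1-yl]prop-2-en-1-ol, via 10-lithiolimonene 2 (not isolated), via dimethyl allylboronate 3 (not isolated)
Conditions: n-BuLi, TMEDA, hexane, rt; B(OMe)3, −78 °C to rt; H2O2, NaOH aq, 0 °C
Reagents that add atoms: hydrogen peroxide, OO
Why: Allylic lithiation of limonene by n-BuLi·TMEDA occurs at the isopropenyl methyl without touching the stereocentre, and borylation–oxidation of the symmetrical 2-substituted allyl anion gives the allylic alcohol.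

Step 2
Reactants: 4 2-[(1S)-4-methylcyclohex-3-en-1-yl]prop-2-en-1-ol
Product: 5 tert-butyl({2-[(1S)-4-methylcyclohex-3-en-1-yl]prop-2-en-1-yl}oxy)diphenylsilane
Conditions: t-BuPh2SiCl, imidazole, DMF, rt
Reagents that add atoms: tert-butyl(chloro)diphenylsilane, CC(C)(C)[Si](Cl)(c1ccccc1)c1ccccc1
Why: Silylation of the primary alcohol gives an ether that survives the acidic methanol of the next step.

Step 3
Reactants: 5 tert-butyl({2-[(1S)-4-methylcyclohex-3-en-1-yl]prop-2-en-1-yl}oxy)diphenylsilane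
Product: 8 (5S)-5-{3-[(tert-butyldiphenylsilyl)oxy]prop-1-en-2-yl}-7,7-dimethoxyheptan-2-one, via methoxy hydroperoxide aldehyde 6 (not isolated), via methoxy hydroperoxide acetal 7 (not isolated)
Conditions: O3, CH2Cl2/MeOH, −78 °C (Sudan Red 7B end point); p-TsOH·H2O (cat.), rt; NaHCO3, Me2S, rt
Reagents that add atoms: ozone, [O-][O+]=O; methanol, CO
Why: Terminally differentiating ozonolysis: the electron-rich trisubstituted ring alkene is cleaved much faster than the 1,1-disubstituted allyl silyl ether, methanol traps the ketone oxide, acid acetalises the aldehyde end and Me2S reduces the hydroperoxide to the methyl ketone.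

Step 4
Reactants: 8 (5S)-5-{3-[(tert-butyldiphenylsilyl)oxy]prop-1-en-2-yl}-7,7-dimethoxyheptan-2-one
Product: 9 (2R)-2-[(3S)-3-{3-[(tert-butyldiphenylsilyl)oxy]prop-1-en-2-yl}-5,5-dimethoxypentyl]-2-methyloxirane
Conditions: Me3S(O)I, NaH, THF; then 8, LaLi3[1,1'-bi-2-naphtholate]3 (5 mol%; the antipode that gives the (R)-epoxide), [2,4,6-(MeO)3C6H2]3P=O (5 mol%), 5 Å MS, THF, rt
Reagents that add atoms: trimethylsulfoxonium iodide, C[S+](C)(C)=O.[I-]
Why: Catalytic asymmetric Corey–Chaykovsky methylene transfer: the chiral lanthanum–lithium binaphtholate differentiates the faces of the methyl ketone and sets C12 as the (R)-2,2-disubstituted epoxide under catalyst control (about 95:5 expected, remote C1 has no influence).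

Step 5
Reactants: 9 (2R)-2-[(3S)-3-{3-[(tert-butyldiphenylsilyl)oxy]prop-1-en-2-yl}-5,5-dimethoxypentyl]-2-methyloxirane
Product: 10 2-{(3S)-5,5-dimethoxy-1-[(2R)-2-methyloxiran-2-yl]pentan-3-yl}prop-2-en-1-ol
Conditions: Bu4NF, THF, 0 °C to rt
Reagents that add atoms: none
Why: Fluoride desilylation is neutral towards the epoxide and the acetal.

Step 6
Reactants: 10 2-{(3S)-5,5-dimethoxy-1-[(2R)-2-methyloxiran-2-yl]pentan-3-yl}prop-2-en-1-ol
Product: 11 2-{(3S)-5,5-dimethoxy-1-[(2R)-2-methyloxiran-2-yl]pentan-3-yl}prop-2-enal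
Conditions: Dess–Martin periodinane, NaHCO3, CH2Cl2, 0 °C
Reagents that add atoms: none
Why: Buffered Dess–Martin oxidation of the only free alcohol gives the 2-substituted acrolein without opening the acid-sensitive epoxide.

Step 7
Reactants: 11 2-{(3S)-5,5-dimethoxy-1-[(2R)-2-methyloxiran-2-yl]pentan-3-yl}prop-2-enal
Product: 13 (4S,7S)-4-(2,2-dimethoxyethyl)-7-(hydroxymethyl)-7-methyl-3-methylideneoxepan-2-one, via epoxy acid 12 (not isolated)
Conditions: NaClO2, NaH2PO4, 2-methyl-2-butene, t-BuOH/H2O, 0 °C; extract; (+)-camphor-10-sulfonic acid (10 mol%), CH2Cl2, 0 °C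
Reagents that add atoms: sodium chlorite, [Na+].[O-]Cl=O
Why: Pinnick oxidation gives the acrylic acid, which under acid catalysis opens the 2,2-disubstituted epoxide at its tertiary carbon in a 7-exo mode with inversion, forming the (12S) lactone C–O bond and the seven-membered ring (intramolecular epoxide opening).

Step 8
Reactants: 13 (4S,7S)-4-(2,2-dimethoxyethyl)-7-(hydroxymethyl)-7-methyl-3-methylideneoxepan-2-one
Product: 14 (2S,5S)-5-(2,2-dimethoxyethyl)-2-methyl-6-methylidene-7-oxooxepane-2-carbaldehyde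
Conditions: Dess–Martin periodinane, NaHCO3, CH2Cl2, 0 °C to rt
Reagents that add atoms: none
Why: Dess–Martin oxidation of the neopentyl primary alcohol gives a non-enolisable α-quaternary aldehyde, so C12 cannot epimerise.

**Fragment B (steps 9–15)**

Step 9
Reactants: 15 pent-3-yn-1-ol
Product: 17 (3E)-4-iodopent-3-en-1-ol, via alkenylzirconocene 16 (not isolated)
Conditions: Cp2Zr(H)Cl (2.5 equiv), THF, rt to 40 °C; I2, THF, 0 °C
Reagents that add atoms: iodine, II
Why: Hydrozirconation is a syn addition in which zirconium equilibrates to the methyl-bearing alkyne carbon, and iodinolysis with retention gives the (E)-2-iodoalkene that becomes C4=C5.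

Step 10
Reactants: 17 (3E)-4-iodopent-3-en-1-ol
Product: 18 (2E)-2,5-diiodopent-2-ene
Conditions: I2, PPh3, imidazole, CH2Cl2, 0 °C
Reagents that add atoms: iodine, II
Why: Appel-type iodination converts the primary alcohol by SN2 and leaves the vinyl iodide untouched.

Step 11
Reactants: 18 (2E)-2,5-diiodopent-2-ene
Product: 19 [(3E)-4-iodopent-3-en-1-yl]triphenylphosphonium iodide
Conditions: PPh3, MeCN, reflux
Reagents that add atoms: triphenylphosphine, c1ccc(cc1)P(c1ccccc1)c1ccccc1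
Why: Only the primary alkyl iodide is quaternised by SN2, since vinyl iodides do not react with phosphines without a metal catalyst.

Step 12
Reactants: 20 3-hydroxybutan-2-one (acetoin, racemic)
Product: 21 3-[(tert-butyldimethylsilyl)oxy]butan-2-one (racemic)
Conditions: t-BuMe2SiCl, imidazole, DMF, rt
Reagents that add atoms: tert-butyl(chloro)dimethylsilane, CC(C)(C)[Si](C)(C)Cl
Why: Silylation gives the α-silyloxy ketone needed for a (Z)-selective Wittig reaction; its stereocentre is later oxidised away.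

Step 13
Reactants: 19 [(3E)-4-iodopent-3-en-1-yl]triphenylphosphonium iodide; 21 3-[(tert-butyldimethylsilyl)oxy]butan-2-one
Product: 23 tert-butyl{[(3Z,6E)-7-iodo-3-methylocta-3,6-dien-2-yl]oxy}dimethylsilane (racemic), via phosphonium ylide 22 (not isolated)
Conditions: NaN(SiMe3)2, THF, −78 °C; then 21, −78 °C to rt
Reagents that add atoms: none
Why: Wittig olefination of an α-silyloxy methyl ketone with a non-stabilised ylide is (Z)-selective (Still-type trisubstituted allylic ether synthesis), placing C9 cis to C6 and creating the skipped diene.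

Step 14
Reactants: 23 tert-butyl{[(3Z,6E)-7-iodo-3-methylocta-3,6-dien-2-yl]oxy}dimethylsilane
Product: 24 (3Z,6E)-7-iodo-3-methylocta-3,6-dien-2-ol (racemic)
Conditions: Bu4NF, THF, 0 °C
Reagents that add atoms: none
Why: Fluoride desilylation frees the allylic alcohol without affecting the vinyl iodide or the olefin geometries.

Step 15
Reactants: 24 (3Z,6E)-7-iodo-3-methylocta-3,6-dien-2-ol
Product: 25 (3Z,6E)-7-iodo-3-methylocta-3,6-dien-2-one
Conditions: Dess–Martin periodinane, NaHCO3, CH2Cl2, 0 °C (used at once)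
Reagents that add atoms: none
Why: Neutral Dess–Martin oxidation gives the methyl ketone without isomerising the (Z)-enone or the skipped diene.

**Union, macrocyclization and end game (steps 16–21)**

Step 16
Reactants: 25 (3Z,6E)-7-iodo-3-methylocta-3,6-dien-2-one; 14 (2S,5S)-5-(2,2-dimethoxyethyl)-2-methyl-6-methylidene-7-oxooxepane-2-carbaldehyde
Product: 27 (4S,7S)-4-(2,2-dimethoxyethyl)-7-[(1R,4Z,7E)-1-hydroxy-8-iodo-4-methyl-3-oxonona-4,7-dien-1-yl]-7-methyl-3-methylideneoxepan-2-one, via dicyclohexylboron enolate 26 (not isolated)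
Conditions: (c-C6H11)2BCl, Et3N, Et2O, −78 to 0 °C; then 14, −78 to −20 °C; MeOH, pH 7 buffer, H2O2, 0 °C
Reagents that add atoms: none
Why: Boron aldol reaction: the methyl-side boron enolate adds only to the aldehyde (not to the methylene lactone), and Felkin–Anh/Cornforth approach anti to ring carbon C13 past the C12 methyl gives the (11R) carbinol.

Step 17
Reactants: 27 (4S,7S)-4-(2,2-dimethoxyethyl)-7-[(1R,4Z,7E)-1-hydroxy-8-iodo-4-methyl-3-oxonona-4,7-dien-1-yl]-7-methyl-3-methylideneoxepan-2-one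
Product: 28 (1R,3R,4Z,7E)-1-[(2S,5S)-5-(2,2-dimethoxyethyl)-2-methyl-6-methylidene-7-oxooxepan-2-yl]-3-hydroxy-8-iodo-4-methylnona-4,7-dien-1-yl acetate
Conditions: CH3CHO (6 equiv), SmI2 (0.3 equiv), THF, −10 °C
Reagents that add atoms: acetaldehyde, CC=O
Why: Evans–Tishchenko reduction: the samarium-bound hemiacetal of the 11-OH delivers hydride intramolecularly to the C9 ketone, giving the 1,3-anti (9R) alcohol and leaving the acetate on O11 in one operation.

Step 18
Reactants: 28 (1R,3R,4Z,7E)-1-[(2S,5S)-5-(2,2-dimethoxyethyl)-2-methyl-6-methylidene-7-oxooxepan-2-yl]-3-hydroxy-8-iodo-4-methylnona-4,7-dien-1-yl acetate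
Product: 29 (1R,3R,4Z,7E)-8-iodo-4-methyl-1-[(2S,5S)-2-methyl-6-methylidene-7-oxo-5-(2-oxoethyl)oxepan-2-yl]-3-[(triethylsilyl)oxy]nona-4,7-dien-1-yl acetate
Conditions: Et3SiOTf (3 equiv), 2,6-lutidine, CH2Cl2, 0 °C; then H2O, rt
Reagents that add atoms: triethylsilyl trifluoromethanesulfonate, CC[Si](CC)(CC)OS(=O)(=O)C(F)(F)F; water, O
Why: The silyl triflate/2,6-lutidine pair silylates the 9-OH and converts the dimethyl acetal through a pyridinium intermediate into the aldehyde on aqueous work-up, leaving acetate, lactone and vinyl iodide intact.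

Step 19
Reactants: 29 (1R,3R,4Z,7E)-8-iodo-4-methyl-1-[(2S,5S)-2-methyl-6-methylidene-7-oxo-5-(2-oxoethyl)oxepan-2-yl]-3-[(triethylsilyl)oxy]nona-4,7-dien-1-yl acetate
Product: 31 9-O-triethylsilyl ether of 34 as the mixture of C3 epimers (14-membered ring closed), via alkenylchromium species 30 (not isolated)
Conditions: CrCl2 (12 equiv), NiCl2 (0.1 equiv), degassed DMSO/THF, rt, syringe-pump addition to 2 mM
Reagents that add atoms: none
Why: Intramolecular Nozaki–Hiyama–Kishi reaction: nickel-catalysed formation of the alkenylchromium reagent keeps the (E) geometry and its aldehyde-selective addition under high dilution closes the 14-membered ring; the C3 configuration formed here is not relied on.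

Step 20
Reactants: 31 9-O-triethylsilyl ether of 34 as the mixture of C3 epimers
Product: 32 3-oxo-9-O-triethylsilyl macrocycle (4E-enone)
Conditions: Dess–Martin periodinane, NaHCO3, CH2Cl2, 0 °C
Reagents that add atoms: none
Why: Dess–Martin oxidation of the only free (allylic) alcohol converges both C3 epimers to one enone under non-basic conditions that do not move the skipped diene into conjugation.

Step 21
Reactants: 32 3-oxo-9-O-triethylsilyl macrocycle (4E-enone)
Product: 34 (1S,3S,4E,7Z,9R,11R,12S)-11-acetoxy-3,9-dihydroxycembra-4,7,15(17)-trien-16,12-olide (target), via 9-O-triethylsilyl ether 33 (not isolated)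
Conditions: (R)-1-methyl-3,3-diphenyl-tetrahydro-1H,3H-pyrrolo[1,2-c][1,3,2]oxazaborole (1 equiv), catecholborane, toluene/CH2Cl2, −78 °C; MeOH; then HF·pyridine, pyridine, THF, 0 °C
Reagents that add atoms: none
Why: Corey–Bakshi–Shibata reduction with the (R)-oxazaborolidine (alkenyl as the large group) gives the (3S) allylic alcohol under reagent control, and buffered HF then removes the silyl ether without acyl migration.

**Compound list**
1 | (S)-(−)-limonene | CC1=CC[C@H](CC1)C(C)=C | starting material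
2 | 10-lithiolimonene | CC1=CC[C@H](CC1)C(=C)C[Li] | intermediate (not isolated)
3 | dimethyl {2-[(1S)-4-methylcyclohex-3-en-1-yl]prop-2-en-1-yl}boronate | CC1=CC[C@H](CC1)C(=C)CB(OC)OC | intermediate (not isolated)
4 | 2-[(1S)-4-methylcyclohex-3-en-1-yl]prop-2-en-1-ol | CC1=CC[C@H](CC1)C(=C)CO | intermediate
5 | tert-butyl({2-[(1S)-4-methylcyclohex-3-en-1-yl]prop-2-en-1-yl}oxy)diphenylsilane | CC1=CC[C@H](CC1)C(=C)CO[Si](c1ccccc1)(c1ccccc1)C(C)(C)C | intermediate
6 | (3S)-3-{3-[(tert-butyldiphenylsilyl)oxy]prop-1-en-2-yl}-6-hydroperoxy-6-methoxyheptanal (C6 epimers) | COC(C)(OO)CC[C@H](C(=C)CO[Si](c1ccccc1)(c1ccccc1)C(C)(C)C)CC=O | intermediate (not isolated)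
7 | dimethyl acetal of 6 | COC(C)(OO)CC[C@H](C(=C)CO[Si](c1ccccc1)(c1ccccc1)C(C)(C)C)CC(OC)OC | intermediate (not isolated)
8 | (5S)-5-{3-[(tert-butyldiphenylsilyl)oxy]prop-1-en-2-yl}-7,7-dimethoxyheptan-2-one | CC(=O)CC[C@H](C(=C)CO[Si](c1ccccc1)(c1ccccc1)C(C)(C)C)CC(OC)OC | intermediate
9 | (2R)-2-[(3S)-3-{3-[(tert-butyldiphenylsilyl)oxy]prop-1-en-2-yl}-5,5-dimethoxypentyl]-2-methyloxirane | C[C@]1(CO1)CC[C@H](C(=C)CO[Si](c1ccccc1)(c1ccccc1)C(C)(C)C)CC(OC)OC | intermediate
10 | 2-{(3S)-5,5-dimethoxy-1-[(2R)-2-methyloxiran-2-yl]pentan-3-yl}prop-2-en-1-ol | C[C@]1(CO1)CC[C@H](C(=C)CO)CC(OC)OC | intermediate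
11 | 2-{(3S)-5,5-dimethoxy-1-[(2R)-2-methyloxiran-2-yl]pentan-3-yl}prop-2-enal | C[C@]1(CO1)CC[C@H](C(=C)C=O)CC(OC)OC | intermediate
12 | 2-{(3S)-5,5-dimethoxy-1-[(2R)-2-methyloxiran-2-yl]pentan-3-yl}prop-2-enoic acid | C[C@]1(CO1)CC[C@H](C(=C)C(O)=O)CC(OC)OC | intermediate (not isolated)
13 | (4S,7S)-4-(2,2-dimethoxyethyl)-7-(hydroxymethyl)-7-methyl-3-methylideneoxepan-2-one | C=C1C(=O)O[C@](C)(CO)CC[C@H]1CC(OC)OC | intermediate
14 | (2S,5S)-5-(2,2-dimethoxyethyl)-2-methyl-6-methylidene-7-oxooxepane-2-carbaldehyde | C=C1C(=O)O[C@](C)(C=O)CC[C@H]1CC(OC)OC | intermediate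
15 | pent-3-yn-1-ol | CC#CCCO | starting material
16 | (E)-alkenylzirconocene chloride from 15 (zirconium on C4, oxygen zirconated; cyclopentadienyl rings drawn η1) | C/C(=C\CCO[Zr](Cl)(C1C=CC=C1)C1C=CC=C1)[Zr](Cl)(C1C=CC=C1)C1C=CC=C1 | intermediate (not isolated)
17 | (3E)-4-iodopent-3-en-1-ol | C/C(I)=C\CCO | intermediate
18 | (2E)-2,5-diiodopent-2-ene | C/C(I)=C\CCI | intermediate
19 | [(3E)-4-iodopent-3-en-1-yl]triphenylphosphonium iodide | C/C(I)=C\CC[P+](c1ccccc1)(c1ccccc1)c1ccccc1.[I-] | intermediate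
20 | 3-hydroxybutan-2-one (acetoin, racemic) | CC(O)C(C)=O | starting material
21 | 3-[(tert-butyldimethylsilyl)oxy]butan-2-one (racemic) | CC(O[Si](C)(C)C(C)(C)C)C(C)=O | intermediate
22 | [(3E)-4-iodopent-3-en-1-ylidene]triphenylphosphorane | C/C(I)=C\CC=P(c1ccccc1)(c1ccccc1)c1ccccc1 | intermediate (not isolated)
23 | tert-butyl{[(3Z,6E)-7-iodo-3-methylocta-3,6-dien-2-yl]oxy}dimethylsilane (racemic) | C/C(I)=C\C/C=C(/C)C(C)O[Si](C)(C)C(C)(C)C | intermediate
24 | (3Z,6E)-7-iodo-3-methylocta-3,6-dien-2-ol (racemic) | C/C(I)=C\C/C=C(/C)C(C)O | intermediate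
25 | (3Z,6E)-7-iodo-3-methylocta-3,6-dien-2-one | C/C(I)=C\C/C=C(/C)C(C)=O | intermediate
26 | (3Z,6E)-7-iodo-3-methylocta-1,3,6-trien-2-yl dicyclohexylborinate | C=C(OB(C1CCCCC1)C1CCCCC1)/C(C)=C\C/C=C(\C)I | intermediate (not isolated)
27 | (4S,7S)-4-(2,2-dimethoxyethyl)-7-[(1R,4Z,7E)-1-hydroxy-8-iodo-4-methyl-3-oxonona-4,7-dien-1-yl]-7-methyl-3-methylideneoxepan-2-one | C=C1C(=O)O[C@](C)([C@H](O)CC(=O)/C(C)=C\C/C=C(\C)I)CC[C@H]1CC(OC)OC | intermediate
28 | (1R,3R,4Z,7E)-1-[(2S,5S)-5-(2,2-dimethoxyethyl)-2-methyl-6-methylidene-7-oxooxepan-2-yl]-3-hydroxy-8-iodo-4-methylnona-4,7-dien-1-yl acetate | C=C1C(=O)O[C@](C)([C@H](OC(C)=O)C[C@@H](O)/C(C)=C\C/C=C(\C)I)CC[C@H]1CC(OC)OC | intermediate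
29 | (1R,3R,4Z,7E)-8-iodo-4-methyl-1-[(2S,5S)-2-methyl-6-methylidene-7-oxo-5-(2-oxoethyl)oxepan-2-yl]-3-[(triethylsilyl)oxy]nona-4,7-dien-1-yl acetate | C=C1C(=O)O[C@](C)([C@H](OC(C)=O)C[C@@H](O[Si](CC)(CC)CC)/C(C)=C\C/C=C(\C)I)CC[C@H]1CC=O | intermediate
30 | alkenylchromium dichloride derived from 29 (chromium in place of iodine) | C=C1C(=O)O[C@](C)([C@H](OC(C)=O)C[C@@H](O[Si](CC)(CC)CC)/C(C)=C\C/C=C(\C)[Cr](Cl)Cl)CC[C@H]1CC=O | intermediate (not isolated)
31 | 9-O-triethylsilyl ether of 34, mixture of C3 epimers (C3 left undefined) | C=C1C(=O)O[C@@]2(C)CC[C@H]1CC(O)/C(C)=C/C/C=C(/C)[C@H](O[Si](CC)(CC)CC)C[C@H]2OC(C)=O | intermediate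
32 | 3-oxo-9-O-triethylsilyl macrocycle (4E-enone) | C=C1C(=O)O[C@@]2(C)CC[C@H]1CC(=O)/C(C)=C/C/C=C(/C)[C@H](O[Si](CC)(CC)CC)C[C@H]2OC(C)=O | intermediate
33 | 9-O-triethylsilyl ether of 34 (3S) | C=C1C(=O)O[C@@]2(C)CC[C@H]1C[C@H](O)/C(C)=C/C/C=C(/C)[C@H](O[Si](CC)(CC)CC)C[C@H]2OC(C)=O | intermediate (not isolated)
34 | (1S,3S,4E,7Z,9R,11R,12S)-11-acetoxy-3,9-dihydroxycembra-4,7,15(17)-trien-16,12-olide (CNP0183491.1) | C=C1C(=O)O[C@@]2(C)CC[C@H]1C[C@H](O)/C(C)=C/C/C=C(/C)[C@H](O)C[C@H]2OC(C)=O | target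

**Totals**
Total step count: 21. Longest linear sequence: 14 steps (1–8, then 16–21, from (S)-limonene); the other branch is steps 9–15.

**Three steps most likely to fail, with fallbacks**

Step 7 (acid-promoted epoxide opening). The 2,2-disubstituted epoxide may rearrange by hydride shift or lose stereochemical fidelity at C12. The fallback makes the tertiary C–O bond through an epoxy alcohol, where titanium-mediated delivery of a carboxylic acid to the distal epoxide carbon is established. It sets out from ketone 8 and comes back to the route at aldehyde 14. Horner–Wadsworth–Emmons olefination of 8 (triethyl phosphonoacetate, NaH, THF) gives ethyl (2E,6S)-6-{3-[(tert-butyldiphenylsilyl)oxy]prop-1-en-2-yl}-8,8-dimethoxy-3-methyloct-2-enoate F1. Reduction with (i-Bu)2AlH gives the allylic alcohol (2E,6S)-6-{3-[(tert-butyldiphenylsilyl)oxy]prop-1-en-2-yl}-8,8-dimethoxy-3-methyloct-2-en-1-ol F2, from which the minor Z isomer is removed. Sharpless asymmetric epoxidation (Ti(OiPr)4, D-(−)-diethyl tartrate, t-BuOOH, −20 °C) gives [(2R,3R)-3-[(3S)-3-{3-[(tert-butyldiphenylsilyl)oxy]prop-1-en-2-yl}-5,5-dimethoxypentyl]-3-methyloxiran-2-yl]methanol F3. Bu4NF gives 2-{(3S)-1-[(2R,3R)-3-(hydroxymethyl)-2-methyloxiran-2-yl]-5,5-dimethoxypentan-3-yl}prop-2-en-1-ol F4. MnO2 oxidises only the allylic alcohol to 2-{(3S)-1-[(2R,3R)-3-(hydroxymethyl)-2-methyloxiran-2-yl]-5,5-dimethoxypentan-3-yl}prop-2-enal F5. NaClO2 gives 2-{(3S)-1-[(2R,3R)-3-(hydroxymethyl)-2-methyloxiran-2-yl]-5,5-dimethoxypentan-3-yl}prop-2-enoic acid F6. Ti(OiPr)4 then delivers the carboxylate to the tertiary carbon with inversion, giving (4S,7S)-7-[(1R)-1,2-dihydroxyethyl]-4-(2,2-dimethoxyethyl)-7-methyl-3-methylideneoxepan-2-one F7, and NaIO4 glycol cleavage returns aldehyde 14.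

Step 16 (aldol; C11 ratio under substrate control). If the Felkin–Anh preference of the α-quaternary aldehyde is weak, control is moved to the reagent. The fallback sets out from ketone 25 and aldehyde 14 and comes back at aldol 27. Ketone 25 is enolised with B-chlorodiisopinocampheylborane (one antipode) and Et3N to (3Z,6E)-7-iodo-3-methylocta-1,3,6-trien-2-yl diisopinocampheylborinate F8. Its addition to 14 is steered by the chiral boron ligands; the antipode that leads to 11R (re-face attack, matched with the Felkin–Anh preference) is assigned by a trial. The same buffered oxidative work-up gives 27.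

Step 19 (chromium-mediated macrocyclization; oligomerisation or low conversion). The ring is then closed as an acylation instead of a carbonyl addition. The fallback sets out from aldehyde 29 and comes back at enone 32, bypassing 31 and step 20. NaClO2 oxidation of 29 gives 2-[(4S,7S)-7-{(1R,3R,4Z,7E)-1-acetoxy-8-iodo-4-methyl-3-[(triethylsilyl)oxy]nona-4,7-dien-1-yl}-7-methyl-3-methylidene-2-oxooxepan-4-yl]acetic acid F9. 2,2'-Dipyridyl disulfide and PPh3 convert it into the S-pyridin-2-yl thioester F10. Intramolecular reductive coupling of the vinyl iodide with the thioester (NiBr2(4,4'-di-tert-butyl-2,2'-bipyridine) cat., Cp2ZrCl2, Zn, 1,3-dimethyl-2-imidazolidinone/THF, high dilution) gives macrocyclic enone 32 directly.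

**Further compounds**
F1 | step 7 | ethyl (2E,6S)-6-{3-[(tert-butyldiphenylsilyl)oxy]prop-1-en-2-yl}-8,8-dimethoxy-3-methyloct-2-enoate | CCOC(=O)/C=C(\C)CC[C@H](C(=C)CO[Si](c1ccccc1)(c1ccccc1)C(C)(C)C)CC(OC)OC
F2 | step 7 | (2E,6S)-6-{3-[(tert-butyldiphenylsilyl)oxy]prop-1-en-2-yl}-8,8-dimethoxy-3-methyloct-2-en-1-ol | OC/C=C(\C)CC[C@H](C(=C)CO[Si](c1ccccc1)(c1ccccc1)C(C)(C)C)CC(OC)OC
F3 | step 7 | [(2R,3R)-3-[(3S)-3-{3-[(tert-butyldiphenylsilyl)oxy]prop-1-en-2-yl}-5,5-dimethoxypentyl]-3-methyloxiran-2-yl]methanol | OC[C@H]1O[C@]1(C)CC[C@H](C(=C)CO[Si](c1ccccc1)(c1ccccc1)C(C)(C)C)CC(OC)OC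
F4 | step 7 | 2-{(3S)-1-[(2R,3R)-3-(hydroxymethyl)-2-methyloxiran-2-yl]-5,5-dimethoxypentan-3-yl}prop-2-en-1-ol | OC[C@H]1O[C@]1(C)CC[C@H](C(=C)CO)CC(OC)OC
F5 | step 7 | 2-{(3S)-1-[(2R,3R)-3-(hydroxymethyl)-2-methyloxiran-2-yl]-5,5-dimethoxypentan-3-yl}prop-2-enal | OC[C@H]1O[C@]1(C)CC[C@H](C(=C)C=O)CC(OC)OC
F6 | step 7 | 2-{(3S)-1-[(2R,3R)-3-(hydroxymethyl)-2-methyloxiran-2-yl]-5,5-dimethoxypentan-3-yl}prop-2-enoic acid | OC[C@H]1O[C@]1(C)CC[C@H](C(=C)C(O)=O)CC(OC)OC
F7 | step 7 | (4S,7S)-7-[(1R)-1,2-dihydroxyethyl]-4-(2,2-dimethoxyethyl)-7-methyl-3-methylideneoxepan-2-one | C=C1C(=O)O[C@](C)([C@H](O)CO)CC[C@H]1CC(OC)OC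
F8 | step 16 | (3Z,6E)-7-iodo-3-methylocta-1,3,6-trien-2-yl diisopinocampheylborinate (isopinocampheyl groups drawn without their configuration) | C=C(OB(C1CC2CC(C1C)C2(C)C)C1CC2CC(C1C)C2(C)C)/C(C)=C\C/C=C(\C)I
F9 | step 19 | 2-[(4S,7S)-7-{(1R,3R,4Z,7E)-1-acetoxy-8-iodo-4-methyl-3-[(triethylsilyl)oxy]nona-4,7-dien-1-yl}-7-methyl-3-methylidene-2-oxooxepan-4-yl]acetic acid | C=C1C(=O)O[C@](C)([C@H](OC(C)=O)C[C@@H](O[Si](CC)(CC)CC)/C(C)=C\C/C=C(\C)I)CC[C@H]1CC(O)=O
F10 | step 19 | S-pyridin-2-yl thioester of F9 | C=C1C(=O)O[C@](C)([C@H](OC(C)=O)C[C@@H](O[Si](CC)(CC)CC)/C(C)=C\C/C=C(\C)I)CC[C@H]1CC(=O)Sc1ccccn1
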